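A direct plan would make the two isoflavone halves separately by deoxybenzoin annulation, 8-chlorodaidzein (A1) and formononetin (A2), methylate A1 selectively at O7 to the 4'-phenol A3, turn C8 of A2 into the ortho-quinone diazide A4 by azo coupling, reductive cleavage and diazotisation, join A3 and A4 by a carbene O–H insertion and demethylate at the end.
Weak point 1, the late ether union of two finished isoflavones: it would have to form the C8–O bond between two ortho substituents by a reaction without close precedent, at the point where most material is invested.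
Weak point 2, the azo coupling/reduction/diazotisation run on A2: three operations that would build no skeletal bond, serve only to activate C8 and rest on C8-over-C6 selectivity.
Weak point 3, the selective 7-O-methylation of A1: it would rely only on an acidity difference between two phenols and would be needed only because the halves are joined late.

**Retrosynthetic overview**
The ring system is cut at both heterocycles, not at the ether: the C8–O–C4' diaryl ether between ring A of the daidzein half and ring B of the 8-chlorodaidzein half is made first, by SNAr between two plain benzenes (2,6-dimethoxyphenol and 4-fluorobenzaldehyde).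
One Friedel–Crafts cinnamoylation and one Claisen–Schmidt condensation then hang a 2'-hydroxychalcone on each side of this ether (bis-chalcone 8).
The key step shifts both ring B aryl groups from C-β to C-α by a twofold oxidative 1,2-aryl migration, as in isoflavone biosynthesis, and closes both pyranone rings C in the same operation, so both C3–aryl bonds, both O1–C2 bonds and both heterocycles appear last.
No C8 activation, no late ether coupling and no phenol differentiation occur; chlorine and the aryloxy group end up at C8 because each ketone has a single ortho hydroxyl, and the three methyl ethers that come with the starting materials fall in one final step.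

Key step: step 5

Assumption: (E)-4-methoxycinnamoyl chloride (4) is taken as a commercial compound; the target is achiral, so no stereocentre has to be set.

**Step 1**
Reactants: 1 2,6-dimethoxyphenol; 2 4-fluorobenzaldehyde
Product: 3 4-(2,6-dimethoxyphenoxy)benzaldehyde
Conditions: K2CO3 (1.5 equiv), DMF, 130 °C, 14 h, N2
Reagents that add atoms: none
Why: Nucleophilic aromatic substitution (SNAr): the para-formyl group activates the fluoride toward the 2,6-dimethoxyphenoxide, the steric load of the future C8–O bond sits only on the phenoxide oxygen because the attacked carbon has two ortho hydrogens, and neither partner can enolise, so the hindered ether should form cleanly while both rings are still simple benzenes.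

**Step 2**
Reactants: 3 4-(2,6-dimethoxyphenoxy)benzaldehyde; 4 (E)-3-(4-methoxyphenyl)prop-2-enoyl chloride ((E)-4-methoxycinnamoyl chloride)
Product: 5 4-{2-hydroxy-6-methoxy-3-[(2E)-3-(4-methoxyphenyl)prop-2-enoyl]phenoxy}benzaldehyde
Conditions: AlCl3 (3.5 equiv) and 4 (1.15 equiv) premixed in CH2Cl2, 3 added at −10 °C, 1 h; then rt, 8 h; ice/2 M HCl
Reagents that add atoms: none
Why: Friedel–Crafts acylation attacks the dimethoxyphenoxy ring at its only doubly activated position (ortho to one methoxy, para to the other; the formyl-bearing ring is deactivated), and AlCl3 chelated between the new ketone and the flanked ortho methoxy group then cleaves only that ether (ortho-selective demethylation), which unmasks the 2'-hydroxyl of a chalcone whose E alkene comes unchanged from the acid chloride.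

**Step 3**
Reactants: 6 2-chloro-1,3-dimethoxybenzene
Product: 7 1-(3-chloro-2-hydroxy-4-methoxyphenyl)ethan-1-one
Conditions: AcCl (1.2 equiv), AlCl3 (2.5 equiv), CH2Cl2, 0 → 40 °C, 5 h; ice/2 M HCl
Reagents that add atoms: acetyl chloride, CC(Cl)=O
Why: Friedel–Crafts acetylation at C4 (equivalent to C6, so a single ketone can form), followed in the same flask by chelation-controlled cleavage of the methoxy group that lies between the new carbonyl and chlorine, gives the hydrogen-bonded ortho-hydroxyacetophenone with the other methyl ether intact.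

**Step 4**
Reactants: 5 the chalcone aldehyde; 7 1-(3-chloro-2-hydroxy-4-methoxyphenyl)ethan-1-one (1.1 equiv)
Product: 8 (2E)-1-(3-chloro-2-hydroxy-4-methoxyphenyl)-3-(4-{2-hydroxy-6-methoxy-3-[(2E)-3-(4-methoxyphenyl)prop-2-enoyl]phenoxy}phenyl)prop-2-en-1-one (bis-chalcone)
Conditions: KOH (50% aq., 10 equiv), EtOH/THF, rt, 36 h, N2; then 2 M HCl to pH 3
Reagents that add atoms: none
Why: Claisen–Schmidt condensation (crossed aldol with E1cB dehydration): 7 is the only partner with an enolisable methyl ketone and 5 carries the only aldehyde, which cannot enolise, so one cross product is possible; the enone already present in 5 is shielded from conjugate addition by its ortho phenoxide and its electron-rich β-aryl group, and the reversible dehydration should give the E alkene.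

**Step 5**
Reactants: 8 the bis(2'-hydroxychalcone)
Product: 10 bisoflavolin J trimethyl ether (8-chloro-7-methoxy-3-(4-{[7-methoxy-3-(4-methoxyphenyl)-4-oxo-4H-chromen-8-yl]oxy}phenyl)-4H-chromen-4-one), via bis(β-keto acetal) 9 (not isolated)
Conditions: PhI(OH)OTs (2.6 equiv), MeOH/HC(OMe)3/CH2Cl2 (2:2:1), rt → 45 °C, 8 h; then conc. HCl (to about 1 M), 60 °C, 3 h
Reagents that add atoms: methanol, CO (its methoxy groups stand in 9 only and leave again in the ring closure)
Why: The trivalent iodine reagent PhI(OH)OTs adds to each enone C=C in methanol (methoxy at the benzylic C-β, phenyliodanyl at C-α), the aryl group on C-β then migrates to C-α through a phenonium ion while iodobenzene leaves, and methanol traps the resulting oxocarbenium ion as the β-keto dimethyl acetal, so that both halves of 8 reach bis-acetal 9. The closest known reaction type is the oxidative rearrangement of single 2'-hydroxychalcones to isoflavones with Tl(NO3)3 or with trivalent iodine reagents in methanol, applied here to two enones of one molecule. On acidification each ring C closes by 6-exo-trig attack of the chelated 2'-hydroxyl on the methoxycarbenium ion released from its acetal, and loss of methanol from the 2-methoxyisoflavanone gives the pyranone. The two α-carbons of 9 arise as a mixture of stereoisomers without control, which is of no consequence because both become sp2 centres of 10. The step needs aryl migration to win over oxidation of the phenol rings and over flavone or aurone formation: both migrating rings carry a para oxygen donor (aryloxy in one half, methoxy in the other), and both phenols are deactivated by the hydrogen bond to their ketone. The regiochemistry of ring closure needs no control, since each ketone has one ortho hydroxyl only, which places chlorine and the aryloxy group at C8 of their chromones.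

**Step 6**
Reactants: 10 bisoflavolin J trimethyl ether
Product: 11 bisoflavolin J (8-chloro-7-hydroxy-3-(4-{[7-hydroxy-3-(4-hydroxyphenyl)-4-oxo-4H-chromen-8-yl]oxy}phenyl)-4H-chromen-4-one)
Conditions: BBr3 (10 equiv), CH2Cl2, −78 °C → rt, 16 h; then MeOH, H2O
Reagents that add atoms: none
Why: Lewis acid ether cleavage: bromide attacks only the methyl carbons of the three boron-complexed aryl methyl ethers, so the diaryl ether (no sp3 carbon on oxygen), the aryl chloride and both pyranones should survive.

**Compound list**
1 | 2,6-dimethoxyphenol | COc1cccc(OC)c1O | starting material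
2 | 4-fluorobenzaldehyde | O=Cc1ccc(F)cc1 | starting material
3 | 4-(2,6-dimethoxyphenoxy)benzaldehyde | COc1cccc(OC)c1Oc1ccc(C=O)cc1 | intermediate
4 | (E)-3-(4-methoxyphenyl)prop-2-enoyl chloride | COc1ccc(/C=C/C(Cl)=O)cc1 | starting material
5 | 4-{2-hydroxy-6-methoxy-3-[(2E)-3-(4-methoxyphenyl)prop-2-enoyl]phenoxy}benzaldehyde | COc1ccc(/C=C/C(=O)c2ccc(OC)c(Oc3ccc(C=O)cc3)c2O)cc1 | intermediate
6 | 2-chloro-1,3-dimethoxybenzene | COc1cccc(OC)c1Cl | starting material
7 | 1-(3-chloro-2-hydroxy-4-methoxyphenyl)ethan-1-one | CC(=O)c1ccc(OC)c(Cl)c1O | intermediate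
8 | (2E)-1-(3-chloro-2-hydroxy-4-methoxyphenyl)-3-(4-{2-hydroxy-6-methoxy-3-[(2E)-3-(4-methoxyphenyl)prop-2-enoyl]phenoxy}phenyl)prop-2-en-1-one | COc1ccc(/C=C/C(=O)c2ccc(OC)c(Oc3ccc(/C=C/C(=O)c4ccc(OC)c(Cl)c4O)cc3)c2O)cc1 | intermediate
9 | 1-(3-chloro-2-hydroxy-4-methoxyphenyl)-2-(4-{3-[3,3-dimethoxy-2-(4-methoxyphenyl)propanoyl]-2-hydroxy-6-methoxyphenoxy}phenyl)-3,3-dimethoxypropan-1-one (mixture of stereoisomers at the two α-carbons) | COc1ccc(C(C(OC)OC)C(=O)c2ccc(OC)c(Oc3ccc(C(C(OC)OC)C(=O)c4ccc(OC)c(Cl)c4O)cc3)c2O)cc1 | intermediate
10 | 8-chloro-7-methoxy-3-(4-{[7-methoxy-3-(4-methoxyphenyl)-4-oxo-4H-chromen-8-yl]oxy}phenyl)-4H-chromen-4-one | O=c1c(-c2ccc(Oc3c(OC)ccc4c(=O)c(-c5ccc(OC)cc5)coc34)cc2)coc2c(Cl)c(OC)ccc12 | intermediate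
11 | bisoflavolin J (achiral) | O=c1c(-c2ccc(Oc3c(O)ccc4c(=O)c(-c5ccc(O)cc5)coc34)cc2)coc2c(Cl)c(O)ccc12 | target

**Step count and risks**
Total step count: 6. Longest linear sequence: 5 steps (steps 1, 2, 4, 5 and 6); step 3 is a one-step side branch.

Steps most likely to fail:

1. Step 5. The trivalent iodine reagent may oxidise the two chelated phenol rings, or the aryloxyphenyl ring may migrate less readily than the anisyl ring, so that half-rearranged material accumulates. The fallback sets out from 8 and replaces aryl migration by an epoxide/aroyl shift. Both 2'-hydroxyls would be capped (MeOCH2Cl, i-Pr2NEt, CH2Cl2) to give the bis(methoxymethyl) ether F1. Both enones would be epoxidised by nucleophilic epoxidation (H2O2, NaOH, MeOH/THF) to the bis(trans-epoxide) F2. BF3·OEt2 in CH2Cl2 at −20 °C would open each epoxide at the benzylic carbon and shift the aroyl group (chalcone epoxide rearrangement) to the bis(α-formyl ketone) F3. HCl in MeOH at 60 °C would remove the methoxymethyl groups and close both pyranones by cyclodehydration, returning to the route at 10.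

2. Step 2. The delocalised cinnamoyl cation may acylate slowly, so that hydroxyalkylation of the electron-rich ring by the AlCl3-activated aldehyde of a second molecule, or conjugate addition of that ring to the activated enone, competes. The fallback sets out from 3 and builds the enone under base instead. Acetylation with the small, fast acetyl cation (AcCl, AlCl3, CH2Cl2, −20 °C → rt, with the same ortho demethylation) would give the keto aldehyde 4-(3-acetyl-2-hydroxy-6-methoxyphenoxy)benzaldehyde F4. Selective acetalisation of the aldehyde (HC(OMe)3, cat. TsOH, MeOH) would give the dimethyl acetal F5, which removes the self-condensation partner. Claisen–Schmidt condensation with 4-methoxybenzaldehyde (KOH, EtOH) would give the chalcone acetal F6, and the aqueous HCl work-up would hydrolyse the acetal, returning to the route at 5.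

3. Step 4. The enolate of 7 may add in conjugate fashion to the enone already present in 5, or hydroxide may scramble that enone by retro-aldol cleavage. The fallback sets out from 7 and forms the second alkene under neutral conditions. α-Bromination (CuBr2, EtOAc/CHCl3, reflux) would give 2-bromo-1-(3-chloro-2-hydroxy-4-methoxyphenyl)ethan-1-one F7. PPh3 in toluene would give the phosphonium bromide F8, and aqueous Na2CO3 the stabilised aroylmethylene ylide F9. Wittig olefination of the aldehyde of 5 with F9 (toluene, 90 °C), which leaves ketones and enones untouched and gives E alkenes, would return to the route at 8.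

**Further compounds**
F1 | step 5 | (2E)-1-[3-chloro-4-methoxy-2-(methoxymethoxy)phenyl]-3-(4-{6-methoxy-2-(methoxymethoxy)-3-[(2E)-3-(4-methoxyphenyl)prop-2-enoyl]phenoxy}phenyl)prop-2-en-1-one | COCOc1c(Cl)c(OC)ccc1C(=O)/C=C/c1ccc(Oc2c(OC)ccc(C(=O)/C=C/c3ccc(OC)cc3)c2OCOC)cc1
F2 | step 5 | bis(trans-epoxide) of F1 (racemic, mixture of diastereomers) | COCOc1c(Cl)c(OC)ccc1C(=O)C1OC1c1ccc(Oc2c(OC)ccc(C(=O)C3OC3c3ccc(OC)cc3)c2OCOC)cc1
F3 | step 5 | 3-[3-chloro-4-methoxy-2-(methoxymethoxy)phenyl]-2-(4-{6-methoxy-2-(methoxymethoxy)-3-[2-(4-methoxyphenyl)-3-oxopropanoyl]phenoxy}phenyl)-3-oxopropanal (mixture of stereoisomers) | COCOc1c(Cl)c(OC)ccc1C(=O)C(C=O)c1ccc(Oc2c(OC)ccc(C(=O)C(C=O)c3ccc(OC)cc3)c2OCOC)cc1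
F4 | step 2 | 4-(3-acetyl-2-hydroxy-6-methoxyphenoxy)benzaldehyde | CC(=O)c1ccc(OC)c(Oc2ccc(C=O)cc2)c1O
F5 | step 2 | 1-{3-[4-(dimethoxymethyl)phenoxy]-2-hydroxy-4-methoxyphenyl}ethan-1-one | CC(=O)c1ccc(OC)c(Oc2ccc(C(OC)OC)cc2)c1O
F6 | step 2 | (2E)-1-{3-[4-(dimethoxymethyl)phenoxy]-2-hydroxy-4-methoxyphenyl}-3-(4-methoxyphenyl)prop-2-en-1-one | COc1ccc(/C=C/C(=O)c2ccc(OC)c(Oc3ccc(C(OC)OC)cc3)c2O)cc1
F7 | step 4 | 2-bromo-1-(3-chloro-2-hydroxy-4-methoxyphenyl)ethan-1-one | O=C(CBr)c1ccc(OC)c(Cl)c1O
F8 | step 4 | [2-(3-chloro-2-hydroxy-4-methoxyphenyl)-2-oxoethyl]triphenylphosphonium bromide | [Br-].O=C(C[P+](c1ccccc1)(c1ccccc1)c1ccccc1)c1ccc(OC)c(Cl)c1O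
F9 | step 4 | 1-(3-chloro-2-hydroxy-4-methoxyphenyl)-2-(triphenyl-λ5-phosphanylidene)ethan-1-one | O=C(C=P(c1ccccc1)(c1ccccc1)c1ccccc1)c1ccc(OC)c(Cl)c1O
A1 | direct plan | 8-chlorodaidzein, 8-chloro-7-hydroxy-3-(4-hydroxyphenyl)-4H-chromen-4-one | O=c1c(-c2ccc(O)cc2)coc2c(Cl)c(O)ccc12
A2 | direct plan | formononetin, 7-hydroxy-3-(4-methoxyphenyl)-4H-chromen-4-one | COc1ccc(cc1)-c1coc2cc(O)ccc2c1=O
A3 | direct plan | 8-chloro-3-(4-hydroxyphenyl)-7-methoxy-4H-chromen-4-one | O=c1c(-c2ccc(O)cc2)coc2c(Cl)c(OC)ccc12
A4 | direct plan | 8-diazonio-3-(4-methoxyphenyl)-4-oxo-4H-chromen-7-olate | COc1ccc(cc1)-c1coc2c([N+]#N)c([O-])ccc2c1=O
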